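**Retrosynthetic overview**

1. The target is cut at C8–C9 and C16–C17: two copper-catalysed sp3–sp3 couplings join two side-chain Grignard reagents to a C10 epoxy core (allylic chloride at C9, epoxy triflate at C16).
2. The core comes from C2h-symmetric (2E,6E)-2,7-dimethylocta-2,6-diene-1,8-diol by a desymmetrising Sharpless mono-epoxidation. This closes the only ring (the oxirane), sets C14 and C15, and makes the two ends chemically different.
3. The diol comes from furan: oxidative dearomatisation, hydrogenation, hydrolysis to succinaldehyde, double Wittig olefination, reduction.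
4. Both side chains come from one bromide: the Shapiro alkenyl cuprate of 6-methylhept-5-en-2-one displaces (S)-lactate triflate with inversion (this centre becomes C18 and C7).
5. The left side chain gains its C3 methyl group by allylic oxidation, chlorination and a Cu-catalysed asymmetric SN2′ methylation.

Assumption: compounds 1, 3, 4, 14 and 17 are bought; target atoms are numbered along the chain from C1 (isopropenyl CH2) to C24 (prenyl CH3), which makes the target (3S,7R,10E,14R,15R,18R).

**Route**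

Step 1
Reactants: 1 ethyl (2S)-2-hydroxypropanoate (ethyl (S)-lactate)
Product: 2 ethyl (2S)-2-[(trifluoromethanesulfonyl)oxy]propanoate
Conditions: Tf2O, 2,6-lutidine, CH2Cl2, −78 → 0 °C
Reagents that add atoms: trifluoromethanesulfonic anhydride, O=S(=O)(OS(=O)(=O)C(F)(F)F)C(F)(F)F
Why: O-triflation of the secondary alcohol does not touch the C–O stereocentre, so the (S) configuration is retained.

Step 2
Reactants: 3 6-methylhept-5-en-2-one; 4 2,4,6-tri(propan-2-yl)benzenesulfonohydrazide
Product: 5 N′-(6-methylhept-5-en-2-ylidene)-2,4,6-tri(propan-2-yl)benzenesulfonohydrazide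
Conditions: MeOH, HCl (cat.), 23 °C
Reagents that add atoms: none
Why: Acid-catalysed hydrazone formation from a ketone and a sulfonylhydrazide sets up the Shapiro reaction; no stereocentre is involved.

Step 3
Reactants: 5 N′-(6-methylhept-5-en-2-ylidene)-2,4,6-tri(propan-2-yl)benzenesulfonohydrazide; 2 ethyl (2S)-2-[(trifluoromethanesulfonyl)oxy]propanoate
Product: 8 ethyl (2S)-2,7-dimethyl-3-methylideneoct-6-enoate, via alkenyllithium 6 (not isolated), via lithium dialkenylcuprate 7 (not isolated)
Conditions: n-BuLi (2.05 equiv per 5), TMEDA, THF, −78 → 0 °C; CuI (0.5 equiv per 5), −78 → −40 °C; 2 (0.45 equiv per 5), −78 → −20 °C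
Reagents that add atoms: none
Why: The Shapiro reaction (kinetic deprotonation at the methyl group) gives the 2-lithio-1-alkene, and its Gilman cuprate displaces the α-triflyloxy ester by SN2 with inversion, so (S)-lactate gives the (S)-α-methyl-β,γ-unsaturated ester whose centre later becomes C18 and C7.

Step 4
Reactants: 8 ethyl (2S)-2,7-dimethyl-3-methylideneoct-6-enoate
Product: 9 (2S)-2,7-dimethyl-3-methylideneoct-6-en-1-ol
Conditions: i-Bu2AlH (2.5 equiv), CH2Cl2, −78 → 0 °C
Reagents that add atoms: none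
Why: 1,2-Reduction of the ester by the non-basic aluminium hydride at low temperature gives the primary alcohol without epimerising the α-centre or conjugating the alkene.

Step 5
Reactants: 9 (2S)-2,7-dimethyl-3-methylideneoct-6-en-1-ol
Product: 10 (7S)-8-bromo-2,7-dimethyl-6-methylideneoct-2-ene
Conditions: CBr4, PPh3, CH2Cl2, 0 °C
Reagents that add atoms: carbon tetrabromide, BrC(Br)(Br)Br
Why: Appel bromination replaces the primary hydroxyl by SN2 at a carbon that is not a stereocentre, so the adjacent (S) centre is untouched.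

Step 6
Reactants: 10 (7S)-8-bromo-2,7-dimethyl-6-methylideneoct-2-ene
Product: 11 (2E,7S)-8-bromo-2,7-dimethyl-6-methylideneoct-2-en-1-ol
Conditions: SeO2 (0.3 equiv), t-BuOOH (2.5 equiv), salicylic acid (0.1 equiv), CH2Cl2, 23 °C, stopped at about 60 % conversion
Reagents that add atoms: tert-butyl hydroperoxide, CC(C)(C)OO
Why: Sharpless catalytic SeO2 allylic oxidation (ene reaction then 2,3-shift) hydroxylates the (E)-methyl of the more electron-rich trisubstituted alkene in preference to the 1,1-disubstituted one.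

Step 7
Reactants: 11 (2E,7S)-8-bromo-2,7-dimethyl-6-methylideneoct-2-en-1-ol
Product: 12 (2E,7S)-8-bromo-1-chloro-2,7-dimethyl-6-methylideneoct-2-ene
Conditions: NCS (1.2 equiv), Me2S (1.3 equiv), CH2Cl2, −20 → 0 °C
Reagents that add atoms: N-chlorosuccinimide, O=C1CCC(=O)N1Cl
Why: Corey–Kim chlorination converts the allylic alcohol into the primary allylic chloride without allylic shift or loss of E geometry.

Step 8
Reactants: 12 (2E,7S)-8-bromo-1-chloro-2,7-dimethyl-6-methylideneoct-2-ene
Product: 13 (3S,7S)-8-bromo-2,3,7-trimethyl-6-methylideneoct-1-ene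
Conditions: MeMgBr (1.2 equiv, slow addition), Cu(O2C-2-thienyl) (CuTC, 3 mol %), O,O′-2,2′-biphenyldiyl N,N-bis[1-(2-methoxyphenyl)ethyl]phosphoramidite (one antipode, 3.3 mol %; the antipode that gives 3S is fixed by a model run on tiglyl chloride), CH2Cl2, −78 °C
Reagents that add atoms: methylmagnesium bromide, C[Mg]Br
Why: Copper-catalysed asymmetric allylic alkylation (SN2′, Alexakis conditions for β-substituted allylic chlorides) delivers methyl to the γ-carbon under control of the chiral Cu–phosphoramidite, which sets C3 (S) and moves the alkene into the isopropenyl position.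

Step 9
Reactants: 14 furan
Product: 15 2,5-dimethoxy-2,5-dihydrofuran (cis/trans mixture)
Conditions: Br2, MeOH, Na2CO3, −10 °C
Reagents that add atoms: methanol, CO
Why: Clauson-Kaas oxidative 1,4-dimethoxylation (bromine adds, methanol captures the oxocarbenium ions) breaks the aromaticity of furan and gives the masked butenedial.

Step 10
Reactants: 15 2,5-dimethoxy-2,5-dihydrofuran
Product: 16 2,5-dimethoxyoxolane (2,5-dimethoxytetrahydrofuran, cis/trans mixture)
Conditions: H2 (1 atm), Raney Ni, MeOH, 23 °C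
Reagents that add atoms: none
Why: Heterogeneous hydrogenation saturates the ring alkene while the two acetal centres survive.

Step 11
Reactants: 16 2,5-dimethoxyoxolane; 17 ethyl 2-(triphenyl-λ5-phosphanylidene)propanoate
Product: 19 diethyl (2E,6E)-2,7-dimethylocta-2,6-dienedioate, via butanedial 18 (not isolated)
Conditions: 0.6 M aq. HCl, 70 °C; NaHCO3 to pH 7; then 17 (2.3 equiv), CH2Cl2, 23 °C
Reagents that add atoms: none
Why: Acid hydrolysis of the bis-acetal frees succinaldehyde, which is trapped at once by a double Wittig olefination with the stabilised ylide to give the (E,E)-diester.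

Step 12
Reactants: 19 diethyl (2E,6E)-2,7-dimethylocta-2,6-dienedioate
Product: 20 (2E,6E)-2,7-dimethylocta-2,6-diene-1,8-diol
Conditions: i-Bu2AlH (4.5 equiv), CH2Cl2, −78 → 0 °C
Reagents that add atoms: none
Why: i-Bu2AlH reduces both conjugated esters by 1,2-addition to the C2h-symmetric bis-allylic alcohol with the E geometry intact.

Step 13
Reactants: 20 (2E,6E)-2,7-dimethylocta-2,6-diene-1,8-diol
Product: 21 (2E)-5-[(2R,3R)-3-(hydroxymethyl)-3-methyloxiran-2-yl]-2-methylpent-2-en-1-ol
Conditions: Ti(OiPr)4 (10 mol %), D-(−)-diisopropyl tartrate (12 mol %), t-BuOOH (0.9 equiv), 4 Å MS, CH2Cl2, −25 °C; unreacted 20 recycled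
Reagents that add atoms: tert-butyl hydroperoxide, CC(C)(C)OO
Why: Katsuki–Sharpless asymmetric epoxidation run to partial conversion: the Ti–D-(−)-tartrate catalyst adds oxygen to the same face of either of the two equivalent allylic alkenes, so one (2R,3R)-monoepoxide forms, which breaks the symmetry, closes the only ring, sets C14 and C15 (R,R) and leaves two chemically different hydroxyls.

Step 14
Reactants: 21 (2E)-5-[(2R,3R)-3-(hydroxymethyl)-3-methyloxiran-2-yl]-2-methylpent-2-en-1-ol
Product: 22 [(2R,3R)-3-[(3E)-5-chloro-4-methylpent-3-en-1-yl]-2-methyloxiran-2-yl]methanol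
Conditions: NCS (2.2 equiv), Me2S (2.4 equiv), CH2Cl2, −20 → 0 °C
Reagents that add atoms: N-chlorosuccinimide, O=C1CCC(=O)N1Cl
Why: Corey–Kim conditions chlorinate only the allylic hydroxyl (the alkoxysulfonium of the epoxy carbinol is not displaced and reverts on work-up), giving the allylic chloride with E geometry retained.

Step 15
Reactants: 22 [(2R,3R)-3-[(3E)-5-chloro-4-methylpent-3-en-1-yl]-2-methyloxiran-2-yl]methanol; 13 (3S,7S)-8-bromo-2,3,7-trimethyl-6-methylideneoct-1-ene
Product: 25 [(2R,3R)-2-methyl-3-[(3E,7R,11S)-4,7,11,12-tetramethyl-8-methylidenetrideca-3,12-dien-1-yl]oxiran-2-yl]methanol, via lithium alkoxide 23 (not isolated), via Grignard reagent 24 (not isolated)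
Conditions: 13, Mg, THF, 23 °C; 22, n-BuLi (1.0 equiv), THF, −78 °C; combine, Li2CuCl4 (5 mol %), −78 → 0 °C
Reagents that add atoms: none
Why: Kochi-type Li2CuCl4-catalysed Grignard–allylic chloride coupling forms C8–C9 by SN2 at the primary carbon with retention of the E-alkene, while the pre-formed alkoxide and the cold trisubstituted epoxide stay intact.

Step 16
Reactants: 25 [(2R,3R)-2-methyl-3-[(3E,7R,11S)-4,7,11,12-tetramethyl-8-methylidenetrideca-3,12-dien-1-yl]oxiran-2-yl]methanol; 10 (7S)-8-bromo-2,7-dimethyl-6-methylideneoct-2-ene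
Product: 29 (2R,3R)-2-[(3R)-3,8-dimethyl-4-methylidenenon-7-en-1-yl]-2-methyl-3-[(3E,7R,11S)-4,7,11,12-tetramethyl-8-methylidenetrideca-3,12-dien-1-yl]oxirane, via lithium alkoxide 26 (not isolated), via epoxy triflate 27 (not isolated), via Grignard reagent 28 (not isolated)
Conditions: 25, n-BuLi (1.0 equiv), Et2O, −78 °C; Tf2O (1.0 equiv), −78 °C; then 28 (from 10, Mg, THF; 1.5 equiv), CuBr·SMe2 (10 mol %), −78 → −30 °C
Reagents that add atoms: none
Why: The primary triflate of the 2,3-epoxy alcohol undergoes CuBr-catalysed Grignard coupling (Kotsuki-type sp3–sp3 coupling) at C16 faster than the trisubstituted epoxide can open, forming C16–C17 with all five stereocentres untouched.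

**Compound list**

1 | ethyl (2S)-2-hydroxypropanoate | C[C@H](O)C(=O)OCC | starting material
2 | ethyl (2S)-2-[(trifluoromethanesulfonyl)oxy]propanoate | C[C@H](OS(=O)(=O)C(F)(F)F)C(=O)OCC | intermediate
3 | 6-methylhept-5-en-2-one | CC(=O)CCC=C(C)C | starting material
4 | 2,4,6-tri(propan-2-yl)benzenesulfonohydrazide | CC(C)c1cc(C(C)C)c(S(=O)(=O)NN)c(C(C)C)c1 | starting material
5 | N′-(6-methylhept-5-en-2-ylidene)-2,4,6-tri(propan-2-yl)benzenesulfonohydrazide | CC(CCC=C(C)C)=NNS(=O)(=O)c1c(C(C)C)cc(C(C)C)cc1C(C)C | intermediate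
6 | (6-methylhepta-1,5-dien-2-yl)lithium | [Li]C(=C)CCC=C(C)C | intermediate (not isolated)
7 | lithium bis(6-methylhepta-1,5-dien-2-yl)cuprate | [Li+].C=C(CCC=C(C)C)[Cu-]C(=C)CCC=C(C)C | intermediate (not isolated)
8 | ethyl (2S)-2,7-dimethyl-3-methylideneoct-6-enoate | CCOC(=O)[C@@H](C)C(=C)CCC=C(C)C | intermediate
9 | (2S)-2,7-dimethyl-3-methylideneoct-6-en-1-ol | OC[C@@H](C)C(=C)CCC=C(C)C | intermediate
10 | (7S)-8-bromo-2,7-dimethyl-6-methylideneoct-2-ene | BrC[C@@H](C)C(=C)CCC=C(C)C | intermediate
11 | (2E,7S)-8-bromo-2,7-dimethyl-6-methylideneoct-2-en-1-ol | BrC[C@@H](C)C(=C)CC/C=C(\C)CO | intermediate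
12 | (2E,7S)-8-bromo-1-chloro-2,7-dimethyl-6-methylideneoct-2-ene | BrC[C@@H](C)C(=C)CC/C=C(\C)CCl | intermediate
13 | (3S,7S)-8-bromo-2,3,7-trimethyl-6-methylideneoct-1-ene | BrC[C@@H](C)C(=C)CC[C@H](C)C(C)=C | intermediate
14 | furan | c1ccoc1 | starting material
15 | 2,5-dimethoxy-2,5-dihydrofuran (cis/trans mixture) | COC1C=CC(OC)O1 | intermediate
16 | 2,5-dimethoxyoxolane (cis/trans mixture) | COC1CCC(OC)O1 | intermediate
17 | ethyl 2-(triphenyl-λ5-phosphanylidene)propanoate | CCOC(=O)C(C)=P(c1ccccc1)(c1ccccc1)c1ccccc1 | starting material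
18 | butanedial | O=CCCC=O | intermediate (not isolated)
19 | diethyl (2E,6E)-2,7-dimethylocta-2,6-dienedioate | CCOC(=O)/C(C)=C/CC/C=C(\C)C(=O)OCC | intermediate
20 | (2E,6E)-2,7-dimethylocta-2,6-diene-1,8-diol | OC/C(C)=C/CC/C=C(\C)CO | intermediate
21 | (2E)-5-[(2R,3R)-3-(hydroxymethyl)-3-methyloxiran-2-yl]-2-methylpent-2-en-1-ol | OC/C(C)=C/CC[C@H]1O[C@]1(C)CO | intermediate
22 | [(2R,3R)-3-[(3E)-5-chloro-4-methylpent-3-en-1-yl]-2-methyloxiran-2-yl]methanol | ClC/C(C)=C/CC[C@H]1O[C@]1(C)CO | intermediate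
23 | lithium [(2R,3R)-3-[(3E)-5-chloro-4-methylpent-3-en-1-yl]-2-methyloxiran-2-yl]methanolate | ClC/C(C)=C/CC[C@H]1O[C@]1(C)C[O-].[Li+] | intermediate (not isolated)
24 | [(2S,6S)-2,6,7-trimethyl-3-methylideneoct-7-en-1-yl]magnesium bromide | Br[Mg]C[C@@H](C)C(=C)CC[C@H](C)C(C)=C | intermediate (not isolated)
25 | [(2R,3R)-2-methyl-3-[(3E,7R,11S)-4,7,11,12-tetramethyl-8-methylidenetrideca-3,12-dien-1-yl]oxiran-2-yl]methanol | C=C(CC[C@H](C)C(=C)C)[C@H](C)CC/C(C)=C/CC[C@H]1O[C@]1(C)CO | intermediate
26 | lithium alkoxide of 25 | C=C(CC[C@H](C)C(=C)C)[C@H](C)CC/C(C)=C/CC[C@H]1O[C@]1(C)C[O-].[Li+] | intermediate (not isolated)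
27 | [(2R,3R)-2-methyl-3-[(3E,7R,11S)-4,7,11,12-tetramethyl-8-methylidenetrideca-3,12-dien-1-yl]oxiran-2-yl]methyl trifluoromethanesulfonate | C=C(CC[C@H](C)C(=C)C)[C@H](C)CC/C(C)=C/CC[C@H]1O[C@]1(C)COS(=O)(=O)C(F)(F)F | intermediate (not isolated)
28 | [(2S)-2,7-dimethyl-3-methylideneoct-6-en-1-yl]magnesium bromide | Br[Mg]C[C@@H](C)C(=C)CCC=C(C)C | intermediate (not isolated)
29 | (2R,3R)-2-[(3R)-3,8-dimethyl-4-methylidenenon-7-en-1-yl]-2-methyl-3-[(3E,7R,11S)-4,7,11,12-tetramethyl-8-methylidenetrideca-3,12-dien-1-yl]oxirane | C=C(CC[C@H](C)C(=C)C)[C@H](C)CC/C(C)=C/CC[C@H]1O[C@]1(C)CC[C@@H](C)C(=C)CCC=C(C)C | target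

**Step count and risks**

Total step count: 16. Longest linear sequence: 9 steps (steps 2 to 8, then 15 and 16; the furan line is 8 steps).

The three steps most likely to fail, each with one fallback:

Step 6 (site selectivity of the SeO2 oxidation between the prenyl alkene and the 1,1-disubstituted alkene). The fallback sets out from bromide 10 and comes back at allylic chloride 12, so step 7 is skipped as well. m-Chloroperbenzoic acid (1.0 equiv, NaHCO3, CH2Cl2, −20 °C) epoxidises the trisubstituted alkene about ten times faster than the 1,1-disubstituted one and gives 2-[(4S)-5-bromo-4-methyl-3-methylidenepentyl]-3,3-dimethyloxirane F1. Diethylaluminium 2,2,6,6-tetramethylpiperidide (benzene, 0 °C, Yamamoto epoxide-to-allylic-alcohol isomerisation) removes a methyl proton and gives (7S)-8-bromo-2,7-dimethyl-6-methylideneoct-1-en-3-ol F2. SOCl2 in Et2O then transposes the allylic system (SNi′) to the primary (E)-chloride 12.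

Step 8 (regio- and enantiocontrol of the methyl SN2′ addition at C3). The fallback sets out from allylic alcohol 11 and comes back at bromide 13. Sharpless epoxidation of 11 (Ti(OiPr)4, D-(−)-diisopropyl tartrate, t-BuOOH, −25 °C) gives [(2R,3R)-3-[(4S)-5-bromo-4-methyl-3-methylidenepentyl]-2-methyloxiran-2-yl]methanol F3. Me2CuLi (Et2O, −40 °C) opens the epoxide at the less hindered secondary carbon with inversion, which fixes C3, and gives (2S,3S,7S)-8-bromo-2,3,7-trimethyl-6-methylideneoctane-1,2-diol F4. 1,1′-Thiocarbonyldiimidazole converts the diol into (4S)-4-[(2S,6S)-7-bromo-6-methyl-5-methylideneheptan-2-yl]-4-methyl-1,3-dioxolane-2-thione F5. 1,3-Dimethyl-2-phenyl-1,3,2-diazaphospholidine at 40 °C (Corey–Hopkins form of the Corey–Winter olefination) removes both oxygens and leaves the isopropenyl group of 13. C3 is then set by the reagent-controlled epoxidation and a stereospecific SN2 opening instead of by the copper catalyst.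

Step 16 (copper-catalysed displacement at the hindered epoxy triflate). The fallback sets out from bromide 10 and epoxy alcohol 25 and comes back at target 29. PhSO2Na in DMF turns 10 into {[(2S)-2,7-dimethyl-3-methylideneoct-6-en-1-yl]sulfonyl}benzene F6. n-BuLi (THF, −78 °C) gives [(2S)-1-(benzenesulfonyl)-2,7-dimethyl-3-methylideneoct-6-en-1-yl]lithium F7, a soft stabilised carbanion that needs no copper. F7 alkylates epoxy triflate 27 (made from 25 as in step 16) to give the C17-(benzenesulfonyl) derivative of the target F8 as a mixture of epimers at C17. Sodium amalgam, Na(Hg), with Na2HPO4 in MeOH at −20 °C removes the sulfonyl group and gives 29; the epoxide and the alkenes are expected to survive these buffered conditions.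

**Further compounds**

F1 | step 6 | 2-[(4S)-5-bromo-4-methyl-3-methylidenepentyl]-3,3-dimethyloxirane (both epimers at the oxirane carbon) | BrC[C@@H](C)C(=C)CCC1OC1(C)C
F2 | step 6 | (7S)-8-bromo-2,7-dimethyl-6-methylideneoct-1-en-3-ol (both epimers at C3) | BrC[C@@H](C)C(=C)CCC(O)C(C)=C
F3 | step 8 | [(2R,3R)-3-[(4S)-5-bromo-4-methyl-3-methylidenepentyl]-2-methyloxiran-2-yl]methanol | BrC[C@@H](C)C(=C)CC[C@H]1O[C@]1(C)CO
F4 | step 8 | (2S,3S,7S)-8-bromo-2,3,7-trimethyl-6-methylideneoctane-1,2-diol | BrC[C@@H](C)C(=C)CC[C@H](C)[C@](C)(O)CO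
F5 | step 8 | (4S)-4-[(2S,6S)-7-bromo-6-methyl-5-methylideneheptan-2-yl]-4-methyl-1,3-dioxolane-2-thione | BrC[C@@H](C)C(=C)CC[C@H](C)[C@@]1(C)COC(=S)O1
F6 | step 16 | {[(2S)-2,7-dimethyl-3-methylideneoct-6-en-1-yl]sulfonyl}benzene | O=S(=O)(C[C@@H](C)C(=C)CCC=C(C)C)c1ccccc1
F7 | step 16 | [(2S)-1-(benzenesulfonyl)-2,7-dimethyl-3-methylideneoct-6-en-1-yl]lithium | [Li]C(S(=O)(=O)c1ccccc1)[C@@H](C)C(=C)CCC=C(C)C
F8 | step 16 | C17-(benzenesulfonyl) derivative of target 29 (epimers at C17) | C=C(CC[C@H](C)C(=C)C)[C@H](C)CC/C(C)=C/CC[C@H]1O[C@]1(C)CC(S(=O)(=O)c1ccccc1)[C@@H](C)C(=C)CCC=C(C)C
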